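The west run levelled off higher than the south run, with side product at 63.7% against 39.9%, and the two charges differed in partner, 0.30 M against 0.20 M.

| flask | starting material | partner | second substrate | third substrate | remark | time |
|---|---|---|---|---|---|---|
| south | 0.20 M | 0.20 M | 0.20 M | 0.20 M | run made earlier |  |
| west | 0.20 M | 0.30 M | 0.20 M | 0.20 M | run made earlier |  |
| east | 0.20 M | 0.40 M | 0.10 M | 0.20 M | run made earlier |  |
| flask | 0.20 M | 0.400 M | 0.200 M | 0.200 M |  | 10 min |

| run | time / min | side product / % | target / % |
|---|---|---|---|
| south | 1.50 | 39.7 | 0 |
| south | 3.00 | 39.4 | 0 |
| south | 5.00 | 40.1 | 0 |
| south | 6.00 | 39.8 | 0.1 |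
| south | 8.00 | 39.5 | 0 |
| south | 10.0 | 40.2 | 0.3 |
| south | 12.0 | 40.4 | 0.4 |
| west | 0.667 | 53.2 | 4.9 |
| west | 2.00 | 62.9 | 0 |
| west | 3.00 | 63.7 | 0 |
| west | 5.00 | 63.9 | 0 |
| west | 8.00 | 63.7 | 0 |
| west | 10.0 | 63.6 | 0 |
| west | 12.0 | 63.6 | 0 |
| east | 1.00 | 73.6 | 6.9 |
| east | 3.00 | 85.5 | 0.1 |
| east | 6.00 | 86.9 | 0 |
| east | 8.00 | 87.5 | 0 |
| east | 12.0 | 87.0 | 0 |

(readings scatter by 0.5 percentage points)

* which holds at 10 min: what has brought the reaction to rest, or that it has not come to rest (all of the starting material has reacted / it is still moving / the partner has run out first)
* the side product standing at 10 min, as a percentage of the starting material charged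
* amount of target if the flask were left three thousand times as long, in percent of the starting material charged

- a species is counted by the starting material in it: one side product counts as two
- the analysis behind the earlier runs scatters by 0.5 percentage points, standard deviation
- the reaction counts as stopped when no species that holds the starting material changes by six tenths of a point or more over the second half of the time

From those two plateaus I kept one number, 0.477, the partner's yield: the moles of starting material that one added mole of partner puts into side product.

The flask differs from the east run in second substrate, 0.200 M against 0.10 M, so I took two extremes. If second substrate is a bystander, the flask repeats the east plateau: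

upper extreme = 87.1%

If it consumes partner mole for mole, its extra charge cancels as much partner:

lower extreme = upper extreme − yield × extra second substrate / starting material = 63.3%

The south and west runs carry the flask's own second substrate, so their line gives the large part directly:

line = 87.5%

The correction is then line minus upper extreme, 0.4 percentage points, inside the scatter of 0.5 points. I therefore stood at the upper extreme, with partner as the limiting reagent and the east run flat from 6.00 min. I also expected no target: the last south reading of 0.4% lies inside that scatter, and the last east reading is 0%.

The forecast agreed with me that the partner has run out first and gave 87.3% side product, but it differed from me with 12.5% target: “the remainder should mostly become target”.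

The flask gave 86.8% side product and 0% target in the long run, and the partner has run out first, with 0% of it left at 10.0 min.

starting material + partner → target (k = 0.330 L mol⁻¹ s⁻¹); second substrate + partner → second product (k = 0.0210 L mol⁻¹ s⁻¹); third substrate + partner → third product (k = 1.20 L mol⁻¹ s⁻¹); second substrate → decomposition product (k = 3.40 × 10⁻⁵ s⁻¹); starting material + target → side product (k = 0.550 L mol⁻¹ s⁻¹); partner → decomposed reagent (k = 0.0620 s⁻¹) At 100 min it still held 13.2% starting material beside 0% target. Reckoned from the south run, this flask's partner's yield came to 0.469, against 0.477 from the plateaus. Carried down to a flask like this one but charged with 0.10 M of partner, 0.477 gives 16.0% side product, and that flask stood at 18.8%.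

The earlier runs and the new flask are simulated with constants of no real substance; scatter was added.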